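The data are calculated for an exercise; noise was put on by code.

What should be done to the flask at 15 h: ash, birch, larch or nothing?

all flasks: substrate 1.5 M; initiator 150 mM
- zeta: coupling partner 1.05 M; temperature 25 °C; the very flask that is asked about, followed so far
- alpha: coupling partner 0.70 M; temperature 20 °C; run made earlier
- flask: coupling partner 1.05 M; temperature 25 °C; time 15 h

| run | time / h | target / % | substrate / % |
|---|---|---|---|
| zeta | 1.50 | 16.2 | 82.6 |
| zeta | 3.00 | 26.8 | 69.2 |
| zeta | 5.00 | 34.7 | 53.7 |
| zeta | 6.00 | 37.3 | 47.5 |
| zeta | 8.00 | 32.6 | 47.2 |
| zeta | 10.0 | 28.2 | 47.7 |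
| alpha | 0.500 | 3.5 | 97.2 |
| alpha | 1.00 | 6.8 | 94.6 |
| alpha | 1.50 | 9.5 | 89.7 |
| alpha | 2.00 | 12.2 | 88.4 |
| alpha | 2.50 | 13.9 | 85.0 |
| alpha | 3.00 | 16.2 | 82.3 |

(readings scatter by 0.5 percentage points)

- ash: at 15 h take out 90% of the target then present, then wait 8.0 h
- birch: at 15 h raise the temperature by 25 K, then wait 8.0 h
- larch: change nothing and wait 8.0 h more

- target taken out counts as made
- candidate steps: initiator -> 2 initiating radical; substrate + initiating radical -> capped initiator + first chain carrier; coupling partner + first chain carrier -> target + second chain carrier; substrate + second chain carrier -> by-product + first chain carrier; 2 second chain carrier -> ended chains; target <-> isomer of the product; 2 coupling partner -> self-condensation product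

1. target, in percent of the substrate first charged, at 15 h
2. what to do for the largest gain in target; "none" if nothing gains more than 2 percentage points (ash / birch / larch / none)
3. target present, with what was taken out counted in, in percent of the substrate first charged, after ash
4. target present, with what was taken out counted in, in percent of the substrate first charged, after larch

In the zeta run, substrate reads 47.5%, 47.2% and 47.7% from 6.00 h on, while target falls. We therefore treat what left the substrate as a fixed pool of target plus isomer of the product, 52.5%. The choice hangs on how this pool divides, so we carry the rest ratio K: the forward rate constant from target to isomer of the product divided by the backward one, which is [isomer of the product]/[target] once both rates balance (the equilibrium constant). Time drops out of it.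

Forward constant = isomer of the product at 5.00 h / area under the target curve until then = 0.110 h⁻¹

Backward constant = (forward constant × mean target − fall of target) / mean isomer of the product = 0.0510 h⁻¹

K = 2.15

Target at rest = pool / (1 + K) = 16.7%

K is a rough reading, since the fall rests on two readings, each with scatter 0.5 percentage points. Relaxing at the sum of both constants, our reckoning gives target 21.9% at 15 h and 18.1% after larch. Ash takes out 19.7% and ends at 27.8% counted in. The zeta run gives K at one temperature, so birch is unread. If the pool holds and settles within the wait, birch passes our ash figure in this flask where the ratio drops below 0.888. We choose ash, and the ratio is what to watch.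

The forecast gives target 23% at 15 h, 20% after larch and 30% after ash, each a little above ours. It also picks ash, holding that “heating cannot restart the chain”.

The flask gives target 21.5% at 15 h, and the best step is birch, gaining 19 points against 5.7 points for ash and −4 points for larch. Ash ends at 27.1% and larch at 17.5%. Left until 150 h, this flask holds target 15.9%, where our K gave 16.7%.

    initiator → 2 initiating radical (k = 3.72 × 10⁻⁴ h⁻¹, Ea = 103 kJ mol⁻¹)
    substrate + initiating radical → capped initiator + first chain carrier (k = 30500 L mol⁻¹ s⁻¹, Ea = 32.0 kJ mol⁻¹)
    coupling partner + first chain carrier → target + second chain carrier (k = 2.74 × 10⁷ L mol⁻¹ h⁻¹, Ea = 41.0 kJ mol⁻¹)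
    substrate + second chain carrier → by-product + first chain carrier (k = 2.87 × 10⁶ L mol⁻¹ h⁻¹, Ea = 42.0 kJ mol⁻¹)
    2 second chain carrier → ended chains (k = 8.70 × 10⁶ L mol⁻¹ s⁻¹, Ea = 9.00 kJ mol⁻¹)
    target ⇌ isomer of the product (K = 2.30, k = 0.109 h⁻¹, Ea = 94.0 kJ mol⁻¹, ΔH = −67.0 kJ mol⁻¹)
    2 coupling partner → self-condensation product (k = 0.0880 L mol⁻¹ h⁻¹, Ea = 73.0 kJ mol⁻¹)
    (constants at 25 °C)

In the flask kept at 50 °C, our K, read at 25 °C, divides the 57.4% of target plus isomer of the product into 18.2% target. That flask at 50 °C holds 44.7% target and 12.7% isomer of the product at 15 h, a ratio of 0.284, which is lower than both K and the 0.888 reckoned for birch.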